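**Retrosynthetic overview**
1. The target is cut back (desilylation, Horner–Wadsworth–Emmons methylenation, C11 reduction, Michael addition at C13, C1 acetylation) to a tetracyclic enone lactone, whose C9 centre is set by base equilibration next to the C11 ketone.
2. The strategy rests on quaternary C8 of ring B: it carries the carboxyl carbon C7 and is linked through C14 to the C13=C12 unit beside the C11 carbinol of ring C, the pattern left by a [3,3] shift of a C7–O–C12 ester with a C12 vinyl group (C13=C14).
3. Ring C and C8 therefore come from the Ireland–Claisen rearrangement of a cis-fused vinyl δ-lactone on the trans A/B hydrindane, run on the 9-epimer.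
4. The lactone comes from two vinyl Grignard additions at C11 and C12, and ring B from an enamine aldol (C6–C8 bond) of a dialdehyde made by ozonolysis of a C5 vinyl and a C9 allyl group.
5. Rings form in the order A (starting material), temporary O1–C11 γ-lactone (fixes C9), B, C7–O–C12 δ-lactone, C (key step), bridging C7–O–C20 lactone.

Key step: step 21

Remark on numbering: kaurane numbering of the target is used for all intermediates (ring A: C1 acetoxy carbon, C2, C3, C4 gem-dimethyl, C5, C10; ring B: C5, C6, C8, C9, C10; ring C: C8, C9, C11, C12, C13, C14; C7 lactone carbonyl on C8; C20 the OCH2 on C10; C15–C17 the acrylate). "Up" is the face of ring B that carries C20, "down" the opposite face.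
Assumption on the chemistry: the boat Claisen transition state of a lactone fused to ring B can deliver C14 only to the face of C8 on which C11 sits. The target has C14 and C11 on opposite faces, so the rearrangement is run on the 9-epimer (C11 down) and C9 is inverted afterwards through the C11 ketone. O1 and O20 are carried as an acetonide, O6 as a TBS ether and O11 as a PMB ether.

**Route**

Step 1
Reactants: 1 4,4-dimethylcyclohexanone; 2 dimethyl carbonate
Product: 3 methyl 5,5-dimethyl-2-oxocyclohexane-1-carboxylate
Conditions: NaH (2.2 equiv), (MeO)2CO, THF, 65 °C; AcOH quench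
Reagents that add atoms: dimethyl carbonate (2), COC(=O)OC
Why: Claisen-type carbomethoxylation of the ketone enolate, driven by formation of the β-keto ester enolate; the ketone is symmetric, so one product forms.

Step 2
Reactants: 3 methyl 5,5-dimethyl-2-oxocyclohexane-1-carboxylate
Product: 5 methyl 3,3-dimethyl-6-oxocyclohex-1-ene-1-carboxylate, via α-phenylselanyl keto ester 4 (not isolated)
Conditions: PhSeCl, pyridine, CH2Cl2, 0 °C; then 30% H2O2, 0 °C to rt
Reagents that add atoms: none
Why: Reich α-selenenylation of the β-keto ester and selenoxide syn-elimination should give the enone ester; only C5 offers β-hydrogens and the quaternary C4 blocks dienol formation.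

Step 3
Reactants: 5 methyl 3,3-dimethyl-6-oxocyclohex-1-ene-1-carboxylate; 6 4,4,5,5-tetramethyl-2-vinyl-1,3,2-dioxaborolane
Product: 7 methyl (1S,6S)-6-ethenyl-5,5-dimethyl-2-oxocyclohexane-1-carboxylate (5-vinyl keto ester; C10 epimerisable)
Conditions: [Rh(OH)((R)-BINAP)]2 (3 mol%), dioxane/H2O 10:1, 40 °C
Reagents that add atoms: vinylboronic acid pinacol ester (6), C=CB1OC(C)(C)C(C)(C)O1
Why: Hayashi–Miyaura rhodium-catalysed asymmetric 1,4-addition; the vinyl–rhodium species inserts the activated C5=C10 bond, and (R)-BINAP is chosen because its sense of addition to cyclohex-2-enone corresponds to the required C5 centre, while C10 settles trans through the enol.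

Step 4
Reactants: 7 5-vinyl keto ester; 8 methyl bromoacetate
Product: 9 methyl (1R,6R)-6-ethenyl-1-(2-methoxy-2-oxoethyl)-5,5-dimethyl-2-oxocyclohexane-1-carboxylate (C9 trans to C6)
Conditions: NaH, THF/DMF, 0 °C; BrCH2CO2Me, rt
Reagents that add atoms: methyl bromoacetate (8), COC(=O)CBr
Why: SN2 C-alkylation of the β-keto ester enolate; allylic strain and the C4 gem-dimethyl group hold the C5 vinyl group pseudo-axial, so the electrophile enters C10 from the other face and C9 ends up trans to C6 (the later trans A/B fusion).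

Step 5
Reactants: 9 keto diester
Product: 11 trans-fused O1–C11 γ-lactone methyl ester (O1 cis to the C20 ester; 5-vinyl), via 1-hydroxy diester 10 (not isolated)
Conditions: NaBH4, MeOH, −20 °C; then TsOH·H2O (10 mol%), PhMe, 80 °C
Reagents that add atoms: none
Why: Borohydride reduction from the face of the CH2CO2Me arm (the other face carries the C20 ester and the vinyl group) should give the 1-hydroxyl cis to C20, and acid-catalysed transesterification (5-exo-trig) closes the γ-lactone between O1 and C11.

Step 6
Reactants: 11 γ-lactone methyl ester; 12 allyl bromide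
Product: 13 9-allyl γ-lactone (allyl anti to C20; H9 syn to C20)
Conditions: LiN(iPr)2, THF, −78 °C; allyl bromide, DMPU, −78 to −30 °C
Reagents that add atoms: allyl bromide (12), C=CCBr
Why: SN2 alkylation of the lactone lithium enolate anti to the axial C20 ester on the neighbouring quaternary C10 sets C9, with C11 tied to O1 on the lower face and C8 pointing toward C5.

Step 7
Reactants: 13 9-allyl γ-lactone
Product: 14 1,11,20-triol (5-vinyl; 9-allyl)
Conditions: LiAlH4, THF, 0 °C to 65 °C; aqueous NaOH work-up
Reagents that add atoms: none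
Why: Exhaustive hydride reduction of the lactone and the ester (acyl substitution, then aldehyde reduction); both alkenes are inert.

Step 8
Reactants: 14 1,11,20-triol
Product: 15 1,20-acetonide 11-ol
Conditions: Me2C(OMe)2, PPTS (cat.), CH2Cl2, rt
Reagents that add atoms: 2,2-dimethoxypropane, COC(C)(C)OC
Why: Thermodynamic transacetalisation; only the 1,20-diol can close a six-membered 1,3-dioxane (the alternatives are seven-membered), so the primary 11-hydroxyl stays free.

Step 9
Reactants: 15 1,20-acetonide 11-ol; 16 acetic anhydride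
Product: 17 1,20-acetonide 11-acetate
Conditions: Ac2O, pyridine, DMAP (cat.), CH2Cl2, rt
Reagents that add atoms: acetic anhydride (16), CC(=O)OC(C)=O
Why: DMAP-catalysed acylation masks O11 during the oxidative steps.

Step 10
Reactants: 17 1,20-acetonide 11-acetate
Product: 18 dialdehyde (C5–CHO as C6; C9–CH2CHO as C8 and C7)
Conditions: O3, CH2Cl2/MeOH 4:1, −78 °C; Me2S, −78 °C to rt
Reagents that add atoms: ozone, [O-][O+]=O
Why: Ozonolysis of both terminal alkenes with reductive work-up should give the 1,6-dialdehyde; acetal and ester are inert.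

Step 11
Reactants: 18 dialdehyde
Product: 19 ring B aldol product (6-OH down; C7 formyl up on C8; C11 down; H5 down)
Conditions: L-proline (30 mol%), DMSO, rt
Reagents that add atoms: none
Why: Proline enamine aldol (5-enolexo cyclisation): only the CH2CHO arm can form an enamine, which adds to the neopentyl C6 aldehyde to close ring B; ring strain places O6 away from the C4 methyl groups (cis to H5), the anti transition state of L-proline is matched to this, and C7 ends trans to O6 and to C11.

Step 12
Reactants: 19 ring B aldol product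
Product: 21 6-hydroxy C7 methyl ester, via 6-hydroxy C7 acid 20 (not isolated)
Conditions: NaClO2, NaH2PO4, 2-methyl-2-butene, tBuOH/H2O, 0 °C; then TMSCHN2, PhMe/MeOH, 0 °C
Reagents that add atoms: sodium chlorite, [Na+].[O-]Cl=O; trimethylsilyldiazomethane, C[Si](C)(C)C=[N+]=[N-]
Why: Pinnick oxidation consumes the β-hydroxy aldehyde before it can dehydrate, and diazomethane-type methylation of the acid gives the ester.

Step 13
Reactants: 21 6-hydroxy C7 methyl ester
Product: 22 6-O-TBS methyl ester 11-acetate
Conditions: TBSOTf, 2,6-lutidine, CH2Cl2, −78 to 0 °C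
Reagents that add atoms: tert-butyldimethylsilyl triflate, CC(C)(C)[Si](C)(C)OS(=O)(=O)C(F)(F)F
Why: Silylation of the hindered secondary alcohol with the silyl triflate; the ether is kept until the last step.

Step 14
Reactants: 22 6-O-TBS methyl ester 11-acetate
Product: 23 11-ol
Conditions: K2CO3, MeOH, 0 °C to rt
Reagents that add atoms: none
Why: Mild methanolysis of the primary acetate; the C7 ester is trans to C11 on ring B and cannot lactonise onto O11.

Step 15
Reactants: 23 11-ol
Product: 24 C11 aldehyde
Conditions: Dess–Martin periodinane, NaHCO3, CH2Cl2, 0 °C to rt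
Reagents that add atoms: none
Why: Dess–Martin oxidation of the primary alcohol under buffered conditions that should leave C9 untouched.

Step 16
Reactants: 24 C11 aldehyde; 25 vinylmagnesium bromide
Product: 26 11-vinyl carbinol (Felkin diastereomer; O11 on the side of C10)
Conditions: CH2=CHMgBr, THF, −78 °C; aqueous NH4Cl
Reagents that add atoms: vinylmagnesium bromide (25), C=C[Mg]Br
Why: Grignard 1,2-addition to the aldehyde, much faster than attack on the hindered ester at −78 °C; Felkin–Anh control with the quaternary C10 anti to the nucleophile sets C11.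

Step 17
Reactants: 26 11-vinyl carbinol
Product: 27 11-O-PMB ether
Conditions: NaH, 4-MeOC6H4CH2Cl, Bu4NI (cat.), DMF, 0 °C to rt
Reagents that add atoms: 4-methoxybenzyl chloride, COc1ccc(CCl)cc1
Why: Williamson etherification; the PMB ether is the chelating α-alkoxy group needed in step 19.

Step 18
Reactants: 27 11-O-PMB ether
Product: 28 C12 aldehyde (α-PMB-oxy)
Conditions: OsO4 (2 mol%), NaIO4, 2,6-lutidine, dioxane/H2O 3:1, rt
Reagents that add atoms: sodium periodate, [Na+].[O-]I(=O)(=O)=O
Why: Lemieux–Johnson cleavage of the only alkene gives the α-alkoxy aldehyde and spares the PMB ether.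

Step 19
Reactants: 28 C12 aldehyde; 25 vinylmagnesium bromide
Product: 29 (11R,12R)-12-vinyl carbinol hydroxy ester (C7 ester up)
Conditions: MgBr2·OEt2, CH2Cl2, −78 °C; then CH2=CHMgBr, −78 °C; aqueous NH4Cl
Reagents that add atoms: vinylmagnesium bromide (25), C=C[Mg]Br
Why: Chelation-controlled (Cram chelate) Grignard addition to the α-PMB-oxy aldehyde gives the syn diol monoether, which puts the C12 vinyl group on the face of the future lactone that carries C10.

Step 20
Reactants: 29 12-vinyl carbinol hydroxy ester
Product: 31 cis-fused C7–O–C12 vinyl lactone (C7 down; H8 and H9 up; 11-OPMB; 6-OTBS; 1,20-acetonide), via hydroxy acid 30 (not isolated)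
Conditions: LiOH, THF/MeOH/H2O, 40 °C, then 1 M HCl; then 2,4,6-Cl3C6H2COCl, Et3N, THF, rt; DMAP, PhMe (2 mM), 80 °C
Reagents that add atoms: none
Why: Saponification and Yamaguchi lactonisation (6-exo-trig acyl substitution); the acid as formed (C7 up) cannot reach O12 without a strained trans-fused ring, but its enolisable acylpyridinium or ketene form epimerises at C8 under Et3N and DMAP and only the C7-down isomer is trapped as the cis-fused lactone.

Step 21
Reactants: 31 cis-fused C7–O–C12 vinyl lactone
Product: 34 ring C acid (C8 quaternary with CO2H up and C14 down; C12=C13; H9 up), via trimethylsilyl ketene acetal 32 (not isolated), via trimethylsilyl ester 33 (not isolated)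
Conditions: Me3SiCl/Et3N (premixed), THF, −78 °C; LiN(iPr)2, −78 °C; then PhMe, 90 °C; MeOH, pH 4 buffer
Reagents that add atoms: none
Why: Silylation of the lactone enolate in the presence of Me3SiCl gives the cyclic C8=C7 ketene acetal 32, which on warming undergoes the Ireland–Claisen [3,3]-sigmatropic shift, the known carbocycle-forming rearrangement of vinyl lactone silyl ketene acetals: C14 bonds to C8 while O–C12 breaks, leaving the C12=C13 alkene and the silyl ester 33 of the C7 acid. Ring C closes by this C8–C14 bond through a boat, bicyclo[2.2.2]octane-like six-centre array in which C9–C11 is the third bridge, the only geometry the six-membered lactone allows. Ring B holds C6 and C10 in the plane of the ketene acetal, so C14 can reach only the lobe of C8 on the side of C11; the new quaternary centre C8 is thus set by C9 and C12 (C11 down, vinyl on the lactone face that carries C10), with C14 entering from below and C7 pushed up, cis to C20. The step needs enolisation without loss of the C6 silyloxy group, which immediate O-silylation at −78 °C secures, and a boat free of torsional strain in ring B, which the 9-epi arrangement secures. The resulting cis B/C junction is corrected at C9 in step 25.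

Step 22
Reactants: 34 ring C acid
Product: 35 11-hydroxy acid
Conditions: DDQ, CH2Cl2/pH 7 buffer 10:1, 0 °C to rt
Reagents that add atoms: none
Why: Oxidative PMB cleavage (benzylic hydride abstraction, then hydrolysis of the oxocarbenium ion) frees the allylic 11-hydroxyl; acetonide and silyl ether are inert.

Step 23
Reactants: 35 11-hydroxy acid
Product: 37 C7–O–C20 lactone 1,11-diol (9-epi), via triol acid 36 (not isolated)
Conditions: PPTS, MeOH, 40 °C; then EDC·HCl, DMAP, CH2Cl2 (5 mM), rt
Reagents that add atoms: none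
Why: Transacetalisation frees the 1,20-diol and carbodiimide lactonisation (6-exo-trig) closes the bridging lactone; O11 is trans to C7 on ring B and O1 would need a seven-membered ring, so only O20 can react intramolecularly.

Step 24
Reactants: 37 C7–O–C20 lactone 1,11-diol
Product: 38 9-epi enone (C11 ketone; C12=C13)
Conditions: MnO2 (excess), CH2Cl2, rt
Reagents that add atoms: none
Why: MnO2 oxidises only the allylic 11-hydroxyl; the saturated 1-hydroxyl is untouched.

Step 25
Reactants: 38 9-epi enone
Product: 39 enone with natural C9 (H9 down; trans B/C)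
Conditions: DBU (2 equiv), PhMe, 70 °C
Reagents that add atoms: none
Why: Base-mediated epimerisation through the C9–C11 enolate under thermodynamic control; in the 9-epimer C11 lies over the C5–C6 bridge beside the 6-OTBS group on an all-cis cyclopentane, whereas after inversion it lies over the flat lactone bridge, so the equilibrium should favour the natural arrangement.

Step 26
Reactants: 39 enone with natural C9; 16 acetic anhydride
Product: 40 1-acetate enone
Conditions: Ac2O, pyridine, DMAP (cat.), CH2Cl2, rt
Reagents that add atoms: acetic anhydride (16), CC(=O)OC(C)=O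
Why: DMAP-catalysed acetylation of the only free hydroxyl installs the acetate of the target.

Step 27
Reactants: 40 1-acetate enone; 41 trimethyl phosphonoacetate
Product: 42 C13 phosphonoacetate adduct (13S; epimers at the phosphorus-bearing carbon)
Conditions: (MeO)2P(O)CH2CO2Me, Cs2CO3 (0.3 equiv), MeCN, 40 °C
Reagents that add atoms: trimethyl phosphonoacetate (41), COC(=O)CP(=O)(OC)OC
Why: Reversible Michael addition of the phosphonate carbanion to the enone; the nucleophile adds to C13 on the face away from the lactone carbonyl under ring C, and thermodynamic control leaves the new substituent equatorial.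

Step 28
Reactants: 42 C13 phosphonoacetate adduct
Product: 43 11-ol (equatorial; 11S)
Conditions: SmI2 (2.5 equiv), iPrOH, HMPA, THF, −20 °C
Reagents that add atoms: none
Why: Single-electron ketone reduction under protonating conditions should give the more stable equatorial alcohol, as dissolving-metal reduction of steroidal 11-ketones does, whereas hydride would attack the open face and give the axial epimer; it is done before the acrylate exists.

Step 29
Reactants: 43 11-ol; 44 formaldehyde
Product: 45 6-O-TBS ether of the target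
Conditions: 37% aqueous HCHO, K2CO3, THF, rt
Reagents that add atoms: formaldehyde (44), C=O
Why: Horner–Wadsworth–Emmons methylenation of the α-phosphono ester gives the 2-substituted acrylate and erases the extra stereocentre.

Step 30
Reactants: 45 6-O-TBS ether of the target
Product: 46 target CNP0421185.1
Conditions: HF·pyridine, pyridine, THF, 0 °C to rt
Reagents that add atoms: none
Why: Fluoride cleavage of the secondary silyl ether under buffered conditions that leave the acetate, lactone and acrylate intact.

**Compound list**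
1 | 4,4-dimethylcyclohexanone | CC1(C)CCC(=O)CC1 | starting material
2 | dimethyl carbonate | COC(=O)OC | starting material
3 | methyl 5,5-dimethyl-2-oxocyclohexane-1-carboxylate (racemic, enolisable) | COC(=O)C1CC(C)(C)CCC1=O | intermediate
4 | methyl 5,5-dimethyl-2-oxo-1-(phenylselanyl)cyclohexane-1-carboxylate (racemic) | COC(=O)C1([Se]c2ccccc2)CC(C)(C)CCC1=O | intermediate
5 | methyl 3,3-dimethyl-6-oxocyclohex-1-ene-1-carboxylate | COC(=O)C1=CC(C)(C)CCC1=O | intermediate
6 | 4,4,5,5-tetramethyl-2-vinyl-1,3,2-dioxaborolane | C=CB1OC(C)(C)C(C)(C)O1 | starting material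
7 | methyl (1S,6S)-6-ethenyl-5,5-dimethyl-2-oxocyclohexane-1-carboxylate | COC(=O)[C@@H]1C(=O)CCC(C)(C)[C@H]1C=C | intermediate
8 | methyl bromoacetate | COC(=O)CBr | starting material
9 | methyl (1R,6R)-6-ethenyl-1-(2-methoxy-2-oxoethyl)-5,5-dimethyl-2-oxocyclohexane-1-carboxylate | COC(=O)C[C@]1(C(=O)OC)C(=O)CCC(C)(C)[C@H]1C=C | intermediate
10 | 1-hydroxy diester (1-OH cis to the C20 ester) | COC(=O)C[C@]1(C(=O)OC)[C@@H](O)CCC(C)(C)[C@H]1C=C | intermediate
11 | trans-fused O1–C11 γ-lactone methyl ester | O=C1C[C@]2(C(=O)OC)[C@@H](O1)CCC(C)(C)[C@H]2C=C | intermediate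
12 | allyl bromide | C=CCBr | starting material
13 | 9-allyl γ-lactone (allyl anti to C20) | O=C1[C@@H](CC=C)[C@]2(C(=O)OC)[C@@H](O1)CCC(C)(C)[C@H]2C=C | intermediate
14 | 1,11,20-triol | OC[C@@H](CC=C)[C@]1(CO)[C@@H](O)CCC(C)(C)[C@H]1C=C | intermediate
15 | 1,20-acetonide 11-ol | OC[C@@H](CC=C)[C@]12COC(C)(C)O[C@H]1CCC(C)(C)[C@H]2C=C | intermediate
16 | acetic anhydride | CC(=O)OC(C)=O | starting material
17 | 1,20-acetonide 11-acetate | CC(=O)OC[C@@H](CC=C)[C@]12COC(C)(C)O[C@H]1CCC(C)(C)[C@H]2C=C | intermediate
18 | dialdehyde | CC(=O)OC[C@@H](CC=O)[C@]12COC(C)(C)O[C@H]1CCC(C)(C)[C@H]2C=O | intermediate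
19 | ring B aldol product (6-OH down, C7 formyl up) | CC1(C)O[C@H]2CCC(C)(C)[C@H]3[C@H](O)[C@@H](C=O)[C@H](COC(C)=O)[C@]23CO1 | intermediate
20 | 6-hydroxy C7 acid | CC1(C)O[C@H]2CCC(C)(C)[C@H]3[C@H](O)[C@@H](C(=O)O)[C@H](COC(C)=O)[C@]23CO1 | intermediate
21 | 6-hydroxy C7 methyl ester | CC1(C)O[C@H]2CCC(C)(C)[C@H]3[C@H](O)[C@@H](C(=O)OC)[C@H](COC(C)=O)[C@]23CO1 | intermediate
22 | 6-O-TBS methyl ester 11-acetate | CC1(C)O[C@H]2CCC(C)(C)[C@H]3[C@H](O[Si](C)(C)C(C)(C)C)[C@@H](C(=O)OC)[C@H](COC(C)=O)[C@]23CO1 | intermediate
23 | 11-ol | CC1(C)O[C@H]2CCC(C)(C)[C@H]3[C@H](O[Si](C)(C)C(C)(C)C)[C@@H](C(=O)OC)[C@H](CO)[C@]23CO1 | intermediate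
24 | C11 aldehyde | CC1(C)O[C@H]2CCC(C)(C)[C@H]3[C@H](O[Si](C)(C)C(C)(C)C)[C@@H](C(=O)OC)[C@H](C=O)[C@]23CO1 | intermediate
25 | vinylmagnesium bromide | C=C[Mg]Br | starting material
26 | 11-vinyl carbinol | CC1(C)O[C@H]2CCC(C)(C)[C@H]3[C@H](O[Si](C)(C)C(C)(C)C)[C@@H](C(=O)OC)[C@H]([C@@H](O)C=C)[C@]23CO1 | intermediate
27 | 11-O-PMB ether | CC1(C)O[C@H]2CCC(C)(C)[C@H]3[C@H](O[Si](C)(C)C(C)(C)C)[C@@H](C(=O)OC)[C@H]([C@@H](OCc4ccc(OC)cc4)C=C)[C@]23CO1 | intermediate
28 | C12 aldehyde | CC1(C)O[C@H]2CCC(C)(C)[C@H]3[C@H](O[Si](C)(C)C(C)(C)C)[C@@H](C(=O)OC)[C@H]([C@@H](OCc4ccc(OC)cc4)C=O)[C@]23CO1 | intermediate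
29 | (11R,12R)-12-vinyl carbinol hydroxy ester | CC1(C)O[C@H]2CCC(C)(C)[C@H]3[C@H](O[Si](C)(C)C(C)(C)C)[C@@H](C(=O)OC)[C@H]([C@@H](OCc4ccc(OC)cc4)[C@H](O)C=C)[C@]23CO1 | intermediate
30 | hydroxy acid | CC1(C)O[C@H]2CCC(C)(C)[C@H]3[C@H](O[Si](C)(C)C(C)(C)C)[C@@H](C(=O)O)[C@H]([C@@H](OCc4ccc(OC)cc4)[C@H](O)C=C)[C@]23CO1 | intermediate
31 | cis-fused C7–O–C12 vinyl lactone (key-step precursor) | CC1(C)O[C@H]2CCC(C)(C)[C@H]3[C@H](O[Si](C)(C)C(C)(C)C)[C@@H]4C(=O)O[C@H](C=C)[C@H](OCc5ccc(OC)cc5)[C@@H]4[C@]23CO1 | intermediate
32 | trimethylsilyl ketene acetal | CC1(C)O[C@H]2CCC(C)(C)[C@H]3[C@H](O[Si](C)(C)C(C)(C)C)C4=C(O[Si](C)(C)C)O[C@H](C=C)[C@H](OCc5ccc(OC)cc5)[C@@H]4[C@]23CO1 | intermediate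
33 | trimethylsilyl ester | CC1(C)O[C@H]2CCC(C)(C)[C@H]3[C@H](O[Si](C)(C)C(C)(C)C)[C@]4(C(=O)O[Si](C)(C)C)CC=C[C@H](OCc5ccc(OC)cc5)[C@@H]4[C@]23CO1 | intermediate
34 | ring C acid (key-step product) | CC1(C)O[C@H]2CCC(C)(C)[C@H]3[C@H](O[Si](C)(C)C(C)(C)C)[C@]4(C(=O)O)CC=C[C@H](OCc5ccc(OC)cc5)[C@@H]4[C@]23CO1 | intermediate
35 | 11-hydroxy acid | CC1(C)O[C@H]2CCC(C)(C)[C@H]3[C@H](O[Si](C)(C)C(C)(C)C)[C@]4(C(=O)O)CC=C[C@H](O)[C@@H]4[C@]23CO1 | intermediate
36 | triol acid | O[C@H]1CCC(C)(C)[C@H]2[C@H](O[Si](C)(C)C(C)(C)C)[C@]3(C(=O)O)CC=C[C@H](O)[C@@H]3[C@]12CO | intermediate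
37 | C7–O–C20 lactone 1,11-diol (9-epi) | O[C@H]1CCC(C)(C)[C@H]2[C@H](O[Si](C)(C)C(C)(C)C)[C@]34CC=C[C@H](O)[C@@H]3[C@]12COC4=O | intermediate
38 | 9-epi enone | O[C@H]1CCC(C)(C)[C@H]2[C@H](O[Si](C)(C)C(C)(C)C)[C@]34CC=CC(=O)[C@@H]3[C@]12COC4=O | intermediate
39 | enone with natural C9 | O[C@H]1CCC(C)(C)[C@H]2[C@H](O[Si](C)(C)C(C)(C)C)[C@]34CC=CC(=O)[C@H]3[C@]12COC4=O | intermediate
40 | 1-acetate enone | CC(=O)O[C@H]1CCC(C)(C)[C@H]2[C@H](O[Si](C)(C)C(C)(C)C)[C@]34CC=CC(=O)[C@H]3[C@]12COC4=O | intermediate
41 | trimethyl phosphonoacetate | COC(=O)CP(=O)(OC)OC | starting material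
42 | C13 phosphonoacetate adduct | CC(=O)O[C@H]1CCC(C)(C)[C@H]2[C@H](O[Si](C)(C)C(C)(C)C)[C@]34C[C@H](C(C(=O)OC)P(=O)(OC)OC)CC(=O)[C@H]3[C@]12COC4=O | intermediate
43 | 11-ol | CC(=O)O[C@H]1CCC(C)(C)[C@H]2[C@H](O[Si](C)(C)C(C)(C)C)[C@]34C[C@H](C(C(=O)OC)P(=O)(OC)OC)C[C@H](O)[C@H]3[C@]12COC4=O | intermediate
44 | formaldehyde | C=O | starting material
45 | 6-O-TBS ether of the target | CC(=O)O[C@H]1CCC(C)(C)[C@H]2[C@H](O[Si](C)(C)C(C)(C)C)[C@]34C[C@H](C(=C)C(=O)OC)C[C@H](O)[C@H]3[C@]12COC4=O | intermediate
46 | target CNP0421185.1 | CC(=O)O[C@H]1CCC(C)(C)[C@H]2[C@H](O)[C@]34C[C@H](C(=C)C(=O)OC)C[C@H](O)[C@H]3[C@]12COC4=O | target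

Total step count: 30. Longest linear sequence: 30 steps (the route is fully linear from 1).

**Steps most likely to fail**

Step 25 (inversion of C9). The equilibrium may not lie far enough toward the natural epimer, or enolisation toward the strained bridge carbon C9 may be too slow. The fallback replaces thermodynamic by kinetic control and sets out from 38. Acetylation of O1 (Ac2O, pyridine, DMAP) should give the 9-epi 1-acetate enone F7. HF·pyridine then removes the silyl group to give the 6-hydroxy 9-epi enone F8. LiN(SiMe3)2 (2.2 equiv, THF, −78 °C) forms the 6-alkoxide and the C9–C11 enolate, and a cold quench with AcOH should protonate C9 on the face next to the now small 6-alkoxide (the other face is covered by the lactone bridge), giving the 9-inverted 6-hydroxy enone F9. TBSOTf and 2,6-lutidine then return 40.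

Step 21 (key rearrangement). The enolate may lose the C6 silyloxy group by β-elimination before it is silylated, or the boat may be too congested beside the silyl ether to rearrange. The fallback closes ring C by an ionic path and sets out from 29. Methyl chloroformate and pyridine should give the allylic methyl carbonate F4. LiN(SiMe3)2 and then Pd(PPh3)4 (zerovalent palladium) in THF bring about an intramolecular Tsuji–Trost allylation: the C8 ester enolate attacks the C14 terminus of the allyl complex, and the short C9–C11 tether again delivers C14 to the face of C11, giving the ring C methyl ester F5. DDQ then frees O11 to give the 11-hydroxy methyl ester F6. PPTS in MeOH followed by TsOH in toluene at 80 °C removes the acetonide and lactonises onto O20 by transesterification, which returns to the route at 37.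

Step 3 (asymmetric vinyl addition). Insertion at the neopentyl β-carbon may be slow, the boronate may protodeboronate, or facial discrimination on this doubly activated enone may be poor. The fallback is a resolution and sets out from 5. CuBr·SMe2-catalysed addition of CH2=CHMgBr (25) with Me3SiCl in THF at −78 °C should give the racemic keto ester, that is 7 together with the mirror-image keto ester F1. Condensation with (S)-1-phenylethylamine (toluene, cat. AcOH, water removal) gives the diastereomeric enamino esters, the (5R) enamino ester F2 from 7 and the (5S) enamino ester F3 from F1, which are separated by crystallisation or chromatography. Hydrolysis of F2 with dilute HCl in THF returns 7.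

Further compounds
F1 | step 3 | mirror-image keto ester (ent-7) | COC(=O)[C@H]1C(=O)CCC(C)(C)[C@@H]1C=C
F2 | step 3 | (5R) enamino ester of 7 with (S)-1-phenylethylamine | COC(=O)C1=C(N[C@@H](C)c2ccccc2)CCC(C)(C)[C@H]1C=C
F3 | step 3 | (5S) enamino ester of F1 with (S)-1-phenylethylamine | COC(=O)C1=C(N[C@@H](C)c2ccccc2)CCC(C)(C)[C@@H]1C=C
F4 | step 21 | allylic methyl carbonate of 29 | CC1(C)O[C@H]2CCC(C)(C)[C@H]3[C@H](O[Si](C)(C)C(C)(C)C)[C@@H](C(=O)OC)[C@H]([C@@H](OCc4ccc(OC)cc4)[C@H](OC(=O)OC)C=C)[C@]23CO1
F5 | step 21 | ring C methyl ester (methyl ester of 34) | CC1(C)O[C@H]2CCC(C)(C)[C@H]3[C@H](O[Si](C)(C)C(C)(C)C)[C@]4(C(=O)OC)CC=C[C@H](OCc5ccc(OC)cc5)[C@@H]4[C@]23CO1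
F6 | step 21 | 11-hydroxy methyl ester | CC1(C)O[C@H]2CCC(C)(C)[C@H]3[C@H](O[Si](C)(C)C(C)(C)C)[C@]4(C(=O)OC)CC=C[C@H](O)[C@@H]4[C@]23CO1
F7 | step 25 | 9-epi 1-acetate enone | CC(=O)O[C@H]1CCC(C)(C)[C@H]2[C@H](O[Si](C)(C)C(C)(C)C)[C@]34CC=CC(=O)[C@@H]3[C@]12COC4=O
F8 | step 25 | 6-hydroxy 9-epi enone | CC(=O)O[C@H]1CCC(C)(C)[C@H]2[C@H](O)[C@]34CC=CC(=O)[C@@H]3[C@]12COC4=O
F9 | step 25 | 9-inverted 6-hydroxy enone | CC(=O)O[C@H]1CCC(C)(C)[C@H]2[C@H](O)[C@]34CC=CC(=O)[C@H]3[C@]12COC4=O
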